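There were 4 questions, and each of them turned on the amount of target at the end of a flask.

    target ⇌ isomer of the product A (K1 = 1.0, k1 = 0.080 s⁻¹, Ea1 = 84.0 kJ mol⁻¹, ΔH1 = 4.00 kJ mol⁻¹)
    starting material ⇌ other conformer (K2 = 0.60, k2 = 0.025 s⁻¹, Ea2 = 74.0 kJ mol⁻¹, ΔH2 = 8.00 kJ mol⁻¹)
    target → over-reaction product (k3 = 0.022 s⁻¹, Ea3 = 88.0 kJ mol⁻¹)
    other conformer → isomer of the product A (k4 = 0.44 s⁻¹, Ea4 = 76.0 kJ mol⁻¹)
    starting material → target (k5 = 0.018 s⁻¹, Ea5 = 82.0 kJ mol⁻¹)
    target ⇌ isomer of the product B (K6 = 1.5, k6 = 0.13 s⁻¹, Ea6 = 88.0 kJ mol⁻¹, ΔH6 = −29.0 kJ mol⁻¹)
    solid substrate ⇌ starting material, rate k7*(cs7 - [starting material]) while solid is left; crystals form when [starting material] > cs7 (cs7 = 0.36 M, k7 = 1.8 s⁻¹)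
    (constants at 25 °C)

| setting | west | north-west | north |
|---|---|---|---|
| solid substrate | 1.0 M | 1.0 M | 1.0 M |
| temperature | 40 °C | 25 °C |  |
| time | 12 s | 12 s | 12 s |
| remark |  |  | at 25 °C until 6.0 s, from then on at 40 °C |

- given per volume of solution although it is solid: solid substrate
- the list of constants is for 25 °C, to be carried to other temperatures by the activation energies and enthalpies
- at the start none of the solid substrate is in solution
- in a conversion other conformer counts as not yet reacted
- what has only dissolved of solid substrate counts as not reacted

- which flask leads in amount of target, in percent of the solid substrate charged ("all alike" within 1.5 percentage points) (west / north-west / north / all alike)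
- how much target is there at the end, in percent of the solid substrate charged: west
- how much target is there at the end, in percent of the solid substrate charged: north-west
- how much target is there at the end, in percent of the solid substrate charged: north

I counted turnovers. While solid lay in a flask I took [starting material] to stand at 0.36 M, because dissolving, at 1.8 s⁻¹, was faster than the two exits to target and to other conformer, which together came to 0.0430 s⁻¹ at 25 °C and 0.192 s⁻¹ at 40 °C. That made a pseudo-zero-order feed. I reckoned 2.31 feed turnovers for west, meaning the exit constant times the time, or how many times the saturated stock of starting material was passed on. North-west had 0.516 and north had 1.41.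

The solid held a reserve of 1.78 such turnovers, the charge above solubility over solubility. North-west and north stayed inside it, but west went over, so I expected the solid to give out in west and my count to run high there.

The feed entered a pool of target and its two isomers. In north-west the relaxation half-lives of target with isomer of the product B and with isomer of the product A, 3.20 s and 4.33 s, each by its own step alone and both ways together, were shorter than 12 s, and the exchange with isomer of the product A sped up by a factor of 5.1 from cold to hot, so I gave target its equilibrium share of the pool: 0.286 cold and 0.340 hot. Over-reaction, at its constant times that share, gave a loss count of 0.492 in west, 0.0754 in north-west and 0.246 in the hot half of north. An evenly fed pool keeps one minus e to the minus count, over the count.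

Share times solubility times feed turnovers times that fraction gave 22.3% in west, 15.3% in north and 5.11% in north-west.

The forecast named west, with 19% there, 4.4% in north-west and 12% in north, holding that “the yield mainly tracks time spent hot”.

The simulation put west first with 17.6%, then north with 12.0% and north-west with 4.59%. My order stood, and each of my figures lay above its result. At 12.0 s the undissolved solid stood at 48.2% in north-west, 23.0% in north and 0% in west, the order the turnovers gave against the reserve.

The neighbouring flask was north-west's recipe kept at 50 °C. Its count was 5.81, above the 2.31 of west, and that many turnovers of the saturated stock exceeded the charge, so I capped the feed at 1.0 M. The loss count rose to 1.50, and the same reckoning, with the capped feed still spread evenly over the time, gave 18.9%, less than my figure for west. That flask ended with 0% solid substrate, 1.57% starting material and 14.5% target, less target than the 17.6% of west.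

The constants used here are assumed; the rest is arithmetic.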